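## Structural features

The target is made of two 2,2-dimethyl-2H-chromenes, rings A/B and rings C/D, joined only through the sp3 carbon C9, which carries a methyl group and is bonded to C3 of ring B and to C6' of ring C. Ring A is a fully substituted acetophloroglucinol: the pyran oxygen O1 is para to the 6-acetyl group, the free 5-OH is chelated to that acetyl group, C7 carries OMe and C8 the only aromatic hydrogen. Ring C has a methoxy group on each carbon next to the C9-bearing carbon and the ring D oxygen para to it. C9 is the only stereocentre (S; CIP order aryl > C3 > CH3 > H) and has no stereogenic neighbour, so its configuration must come from a reagent or catalyst. The fragile groups are the two styrene-type pyran double bonds (that of ring D, cis-disubstituted, is the easier to hydrogenate or hydrate), the acetyl group (enolisable and electrophilic) and the benzylic, allylic C9–H bond. The real difficulty is the crowded C3–C9–aryl junction, which lies between a 2,6-dimethoxyaryl group and an alkene carbon whose other neighbour is the quaternary C2, and which must be formed enantioselectively without a directing group. The key step uses the fact that C3 of ring B carries C9: with C9 as a carbonyl carbon, C3 is an enolate carbon and the gem-dimethyl carbon C2 is the β-carbon of an enone, so O1–C2 and C3–C4 are the bonds of a phenoxide conjugate addition followed by aldol condensation onto a formyl carbon (C4) on ring A.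

## Logic of the disconnections

**17 to 15 and 16.** The O1'–C2' and C4'–C4a' bonds of ring D are cut first, so ring D is made last. Its cis-disubstituted double bond would not survive the hydrogenation that sets C9, and the two ortho carbons of the phenol in 15 are interchangeable, so no regiochemical question arises. The cut removes one ring and five carbons. The forward step must condense 16 at a ring carbon of 15 without touching the acetyl methyl group or the C9–H bond.

**15 to 14.** Only the O–CH2 bond of an acetal is cut. The ring C oxygen has to stay masked from step 2 to step 7 against hot phenoxide, organometallic reagents and silylation. The forward step needs an acid mild enough to leave the ring B double bond and C9 alone.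

**14 to 13.** The C9–H bond (and one C–H bond of the methyl group) is cut, which turns the stereocentre into a prochiral 1,1-disubstituted alkene. With no neighbouring stereocentre and no directing group, catalyst control on an alkene is the most direct option, and every compound before 14 is then achiral or racemic. The forward step must select one alkene face and must reduce the terminal double bond but not the C3=C4 bond.

**13 to 10.** The C9–CH3 bond is cut (formed as a C–C bond to a carbonyl carbon, followed by loss of water). This methyl carbon is the only skeletal atom that the union of the two halves does not supply, and removing it exposes the ketone the key step needs. The forward step must bring a methyl nucleophile to a hindered, non-enolisable ketone while the acetyl group and the ring A phenol are masked in the same flask.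

**10 to 2 and 7.** O1–C2 and C3–C4 are cut, which splits the molecule into its two aryl halves of similar size and opens ring B. All skeletal carbons except the C9 methyl group are then present in two simple aryl carbonyl compounds. The forward step must make a tertiary alkyl aryl ether by conjugate addition to a fully substituted β-carbon, use the hydroxyl para to the acetyl group rather than the chelated one, and leave the acetyl methyl group uncondensed.

**7 to 4 and 5 (through 6), and 4 to 3.** The bond between the carbonyl carbon and the vinyl carbon is cut, then the acetal. The substitution pattern of ring C is bought with 3, so no ring metalation or regiochemistry is involved. A silyl ether on this oxygen was rejected: an aryl silyl ether para to an acyl group is liable to be transferred to phenoxide under the hot carbonate conditions of step 5. An acetal is inert there, but it would steer a ring lithiation to the wrong carbon, which is why the carbonyl carbon comes with 3 rather than from a metalation. The forward steps need only a 1,2-addition and a neutral oxidation of an ionisable carbinol.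

**2 to 1.** The bond between the formyl carbon and the ring carbon between the two hydroxyls is cut. This leaves a purchasable acetophenone, and the forward step must formylate C3 rather than C5.

## Other disconnections considered

**Alternative 1:** The cut removes both methyl groups from C2 and opens O1–C2, so ring B is traced back to the coumarin A2 (same spatial arrangement at C9 as the target; the descriptor becomes R only because the lactone carbon raises the CIP rank of C3). In the forward sense MeMgBr with CeCl3 would add twice to the lactone carbonyl, and mild acid would close the phenol onto the tertiary allylic carbon to give the bromo MOM ether A1.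
- In its favour: coumarins are assembled by dependable condensations, and the slow conjugate addition to a fully substituted β-carbon is avoided. The stereocentre can be made beforehand in a small acyclic precursor by conjugate-addition catalysis. On this point it is better than the chosen plan, which must hydrogenate a hindered diene.
- Against it here: excess methyl Grignard reagent cannot coexist with the acetyl group, so the acetyl group is carried as bromine with the 5-OH as a MOM ether and restored later by halogen–lithium exchange, acetylation and deprotection. After the first addition the ring-opened enone has the doubly activated C9–H bond in its γ-position, so dienolate formation could erode the configuration. The key step adds only two methyl carbons and no bond between the halves.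
- Comparison: on structure the two plans are equal (same ring B, same phenol/carbonyl relationship on ring A). On mechanism Alternative 1 is less sensitive to hindrance at C2 but more exposed to base at C9. On step economy the chosen plan should be shorter by about three to four steps.

**Alternative 2:** Ring C is taken apart completely: three of its C–C bonds are cut. In the forward sense, irradiation of the diazo ketone A4 in the presence of the siloxyalkyne A5 would lead, through Wolff rearrangement, ketene–alkyne [2+2] cycloaddition, 4π-electrocyclic opening and 6π-electrocyclic closure, to the chromanone A3.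
- In its favour: the substitution pattern of ring C, including two differentiated oxygens, is fixed by construction. The C9–aryl bond is never made at a hindered centre, and the stereocentre sits in A5 before the arene exists. In regiochemical certainty it is better than the chosen plan, and in avoiding a late asymmetric hydrogenation it is at least its equal.
- Against it here: A5 is an ynol silyl ether with a propargylic stereocentre next to a chromene and needs a multistep, epimerisation-prone preparation. The irradiation must be carried out on a molecule that contains a photochromic 2H-chromene and an aryl bromide. After the key step, two oxygens must still be methylated, the chromanone reduced and dehydrated to ring D, and bromine exchanged for the acetyl group.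
- Comparison: on mechanism the pericyclic cascade is elegant but depends on light-sensitive functionality, whereas the chosen domino is polar and thermal. On step economy the chosen plan is clearly shorter and joins the halves with less post-processing.

**Alternative 3:** C3=C4 and C9=CH2 are cut. In the forward sense the enyne A7 would undergo exo ring-closing enyne metathesis with the second-generation Grubbs catalyst (H2IMes)(PCy3)Cl2Ru=CHPh under ethylene to give the diene A6, the silyl analogue of 13.
- In its favour: the diene is reached with the acetyl group in place, so no methyl nucleophile has to be used next to the acetyl group and no dehydration is needed. In this respect it is better than the chosen plan. Ruthenium carbenes tolerate ketones and phenols.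
- Against it here: A7 requires a tertiary propargyl aryl ether whose alkyne carries the 2,6-dimethoxyaryl group, that is, a coupling of an electron-rich, di-ortho-substituted aryl halide and an ortho-vinylation on the ring A fragment. An alkyne flanked by a quaternary carbon and a di-ortho-substituted arene is a poor partner for a ruthenium carbene.
- Comparison: the stereochemical problem is unchanged (equal), since the same kind of diene must be hydrogenated. On step economy the linear sequence on the ring A fragment is longer than in the chosen plan.

Key step: step 5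

Assumption: hydrogen delivery to the Re face of C9 is favoured by one enantiomer of the PHOX ligand; a calibration run of step 7 settles which.

## Route

Step 1
Reactants: 1 1-(2,4-dihydroxy-6-methoxyphenyl)ethanone
Product: 2 3-acetyl-2,6-dihydroxy-4-methoxybenzaldehyde
Conditions: Cl2CHOMe, TiCl4, CH2Cl2, 0 °C → rt; then 1 M aq. HCl
Reagents that add atoms: dichloromethyl methyl ether, COC(Cl)Cl; water, O
Why: Rieche formylation (electrophilic aromatic substitution by the TiCl4-activated chloro(methoxy)methyl cation, then hydrolysis of the α-chloro ether). Both free ring carbons are activated by the same three oxygen donors, but C3 is ortho to both titanium-bound phenolic oxygens and lies between the two small OH groups, whereas C5 is ortho to only one and next to OMe, so delivery to C3 is expected; the new formyl group deactivates the ring against a second substitution.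

Step 2
Reactants: 3 4-hydroxy-2,6-dimethoxybenzaldehyde
Product: 4 2,6-dimethoxy-4-(methoxymethoxy)benzaldehyde
Conditions: MOMCl, iPr2NEt, CH2Cl2, 0 °C → rt
Reagents that add atoms: chloromethyl methyl ether, COCCl
Why: O-alkylation of an acidic, vinylogous-acid phenol with an α-chloro ether. The acetal is inert to hot phenoxide, organolithium reagents and hydrogenation and is removed later by mild acid.

Step 3
Reactants: 4 2,6-dimethoxy-4-(methoxymethoxy)benzaldehyde; 5 (2-methylprop-1-en-1-yl)magnesium bromide
Product: 6 rac-1-[2,6-dimethoxy-4-(methoxymethoxy)phenyl]-3-methylbut-2-en-1-ol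
Conditions: THF, −78 → 0 °C; then aq. NH4Cl (crude 6 used directly)
Reagents that add atoms: none
Why: Grignard 1,2-addition to an aldehyde. The carbinol stereocentre is formed racemic and is removed in step 4; because this 2,4,6-trioxygenated benzylic, allylic alcohol ionises easily, it is not chromatographed.

Step 4
Reactants: 6 rac-1-[2,6-dimethoxy-4-(methoxymethoxy)phenyl]-3-methylbut-2-en-1-ol
Product: 7 1-[2,6-dimethoxy-4-(methoxymethoxy)phenyl]-3-methylbut-2-en-1-one
Conditions: MnO2, CH2Cl2, rt
Reagents that add atoms: none
Why: MnO2 oxidation of an allylic and benzylic secondary alcohol under neutral conditions, which avoids acid-induced ionisation of 6 and cannot over-oxidise.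

Step 5
Reactants: 2 3-acetyl-2,6-dihydroxy-4-methoxybenzaldehyde; 7 1-[2,6-dimethoxy-4-(methoxymethoxy)phenyl]-3-methylbut-2-en-1-one
Product: 10 (6-acetyl-5-hydroxy-7-methoxy-2,2-dimethyl-2H-chromen-3-yl)[2,6-dimethoxy-4-(methoxymethoxy)phenyl]methanone, via oxa-Michael adduct 8 (not isolated), via aldol adduct 9 (not isolated)
Conditions: K2CO3 (1 equiv per 2), 2 (1.5 equiv), 4 Å MS, 1,4-dioxane, 100 °C
Reagents that add atoms: none
Why: Carbonate forms the phenoxide of 2, whose oxygen para to the acetyl group adds to the β-carbon of 7 and so makes the O1–C2 bond and the enolate of 8. The enolate carbon then attacks the formyl group on the neighbouring ring carbon in a 6-exo-trig aldol closure (C3–C4) that completes ring B as the β-hydroxy ketone 9. E1cB loss of water from 9 is irreversible, gives the conjugated chromene 10 and draws the two reversible steps before it forward. The closest known reaction type is the carbonate- or amine-mediated domino oxa-Michael/aldol condensation of salicylaldehydes with enals and enones to 3-acyl-2H-chromenes, which includes β,β-dimethyl acceptors such as 3-methylbut-2-enal. No stereocentre remains, because the two centres of 9 are erased by the dehydration. Site selectivity between the two hydroxyls is needed and rests on sterics: the reacting oxygen is flanked by CHO and H, whereas the other is chelated and wedged between CHO and acetyl, where a tertiary alkyl aryl ether is much more congested, and the desired product keeps the acetyl–OH chelate. Condensation of the acetyl methyl group with the aldehyde is held back by the weak, sparingly soluble base and by the deactivation of both carbonyl groups in the phenoxide, and 7 has no hydrogen on the aryl side of its carbonyl group and cannot self-condense. The perpendicular 2,6-dimethoxyaryl group leaves the enone carbonyl unconjugated with the arene, so the β-carbon keeps its electrophilicity, and the MOM ether is inert to hot phenoxide.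

Step 6
Reactants: 10 (6-acetyl-5-hydroxy-7-methoxy-2,2-dimethyl-2H-chromen-3-yl)[2,6-dimethoxy-4-(methoxymethoxy)phenyl]methanone
Product: 13 1-(3-{1-[2,6-dimethoxy-4-(methoxymethoxy)phenyl]ethenyl}-5-hydroxy-7-methoxy-2,2-dimethyl-2H-chromen-6-yl)ethanone, via bis(trimethylsilyl) ketone 11 (not isolated), via silylated tertiary carbinol 12 (not isolated)
Conditions: LiN(SiMe3)2, Me3SiCl, THF, −78 → 0 °C; volatiles removed; MeLi/CeCl3, THF, −78 °C; then 1 M aq. HCl, 0 °C → rt
Reagents that add atoms: methyllithium, C[Li]
Why: In situ masking followed by organocerium 1,2-addition and E1 dehydration: the phenol becomes a silyl ether and the acetyl group, the only enolisable ketone, a silyl enol ether, while the aroyl ketone of 10 has no α-hydrogen and stays free for the weakly basic, hindrance-tolerant MeCeCl2. The acidic quench removes both silyl groups and ionises the 2,4,6-trioxygenated benzylic, allylic carbinol, whose cation can only lose a methyl proton, so the terminal alkene of 13 results.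

Step 7
Reactants: 13 1-(3-{1-[2,6-dimethoxy-4-(methoxymethoxy)phenyl]ethenyl}-5-hydroxy-7-methoxy-2,2-dimethyl-2H-chromen-6-yl)ethanone
Product: 14 1-(3-{(1S)-1-[2,6-dimethoxy-4-(methoxymethoxy)phenyl]ethyl}-5-hydroxy-7-methoxy-2,2-dimethyl-2H-chromen-6-yl)ethanone
Conditions: [Ir(cod)(tBu-PHOX)]B[3,5-(CF3)2C6H3]4 (2 mol %, using the ligand enantiomer that gives 9S), H2 (1 bar), CH2Cl2, rt
Reagents that add atoms: none
Why: Iridium N,P-ligand-catalysed asymmetric hydrogenation of an unfunctionalised 1,1-disubstituted alkene (tBu-PHOX = 4-tert-butyl-2-[2-(diphenylphosphanyl)phenyl]-4,5-dihydro-1,3-oxazole); the catalyst distinguishes the perpendicular 2,6-dimethoxyaryl group from the flatter chromenyl group and must deliver hydrogen to the Re face of C9 (priorities aryl > C3 > CH2) to give 9S, so the stereocentre is set under catalyst control. The terminal alkene has no allylic hydrogen, so isomerisation cannot erode the selectivity, and the trisubstituted C3=C4 bond between quaternary C2 and the new tertiary C9, the acetyl group, the acetal and the phenol should be left at 1 bar.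

Step 8
Reactants: 14 1-(3-{(1S)-1-[2,6-dimethoxy-4-(methoxymethoxy)phenyl]ethyl}-5-hydroxy-7-methoxy-2,2-dimethyl-2H-chromen-6-yl)ethanone
Product: 15 1-{5-hydroxy-3-[(1S)-1-(4-hydroxy-2,6-dimethoxyphenyl)ethyl]-7-methoxy-2,2-dimethyl-2H-chromen-6-yl}ethanone
Conditions: HCl (2 M), MeOH, 40 °C
Reagents that add atoms: none
Why: Acid-catalysed acetal exchange with methanol (MOM cleavage). C9 should keep its configuration because protonation of the C3=C4 bond occurs at C3 and gives the ring A-stabilised C4 cation, a pathway that does not involve the C9–H bond.

Step 9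
Reactants: 15 1-{5-hydroxy-3-[(1S)-1-(4-hydroxy-2,6-dimethoxyphenyl)ethyl]-7-methoxy-2,2-dimethyl-2H-chromen-6-yl}ethanone; 16 3-methylbut-2-enal
Product: 17 1-{3-[(1S)-1-(5,7-dimethoxy-2,2-dimethyl-2H-chromen-6-yl)ethyl]-5-hydroxy-7-methoxy-2,2-dimethyl-2H-chromen-6-yl}ethanone
Conditions: 16 (3 equiv), ethylenediammonium diacetate H3NCH2CH2NH3(OAc)2 (20 mol %), toluene, 110 °C
Reagents that add atoms: none
Why: Chromenylation (formal [3+3] annulation): the iminium-activated enal is attacked by the ortho carbon of the phloroglucinol-type phenol, elimination gives the ortho-quinone methide and oxa-6π-electrocyclisation closes ring D. The two ortho carbons of the ring C phenol are equivalent and the ring A phenol has no free ortho carbon, so one constitution is expected, and C9 is not involved.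

## Compound list

1 | 1-(2,4-dihydroxy-6-methoxyphenyl)ethanone | CC(=O)c1c(O)cc(O)cc1OC | starting material
2 | 3-acetyl-2,6-dihydroxy-4-methoxybenzaldehyde | CC(=O)c1c(O)c(C=O)c(O)cc1OC | intermediate
3 | 4-hydroxy-2,6-dimethoxybenzaldehyde | COc1cc(O)cc(OC)c1C=O | starting material
4 | 2,6-dimethoxy-4-(methoxymethoxy)benzaldehyde | COCOc1cc(OC)c(C=O)c(OC)c1 | intermediate
5 | (2-methylprop-1-en-1-yl)magnesium bromide | CC(C)=C[Mg]Br | starting material
6 | rac-1-[2,6-dimethoxy-4-(methoxymethoxy)phenyl]-3-methylbut-2-en-1-ol (racemate) | COCOc1cc(OC)c(C(O)C=C(C)C)c(OC)c1 | intermediate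
7 | 1-[2,6-dimethoxy-4-(methoxymethoxy)phenyl]-3-methylbut-2-en-1-one | COCOc1cc(OC)c(C(=O)C=C(C)C)c(OC)c1 | intermediate
8 | 3-acetyl-6-({4-[2,6-dimethoxy-4-(methoxymethoxy)phenyl]-2-methyl-4-oxobutan-2-yl}oxy)-2-hydroxy-4-methoxybenzaldehyde (oxa-Michael adduct) | CC(=O)c1c(O)c(C=O)c(OC(C)(C)CC(=O)c2c(OC)cc(OCOC)cc2OC)cc1OC | intermediate (not isolated)
9 | 1-{3-[2,6-dimethoxy-4-(methoxymethoxy)benzoyl]-4,5-dihydroxy-7-methoxy-2,2-dimethyl-3,4-dihydro-2H-chromen-6-yl}ethanone (aldol adduct, mixture of stereoisomers) | COc1cc2c(c(O)c1C(C)=O)C(O)C(C(=O)c1c(OC)cc(OCOC)cc1OC)C(C)(C)O2 | intermediate (not isolated)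
10 | (6-acetyl-5-hydroxy-7-methoxy-2,2-dimethyl-2H-chromen-3-yl)[2,6-dimethoxy-4-(methoxymethoxy)phenyl]methanone | COc1cc2c(c(O)c1C(C)=O)C=C(C(=O)c1c(OC)cc(OCOC)cc1OC)C(C)(C)O2 | intermediate
11 | [2,6-dimethoxy-4-(methoxymethoxy)phenyl]{7-methoxy-2,2-dimethyl-5-(trimethylsilyloxy)-6-[1-(trimethylsilyloxy)ethenyl]-2H-chromen-3-yl}methanone | COc1cc2c(c(O[Si](C)(C)C)c1C(=C)O[Si](C)(C)C)C=C(C(=O)c1c(OC)cc(OCOC)cc1OC)C(C)(C)O2 | intermediate (not isolated)
12 | rac-1-[2,6-dimethoxy-4-(methoxymethoxy)phenyl]-1-{7-methoxy-2,2-dimethyl-5-(trimethylsilyloxy)-6-[1-(trimethylsilyloxy)ethenyl]-2H-chromen-3-yl}ethanol (racemate) | COc1cc2c(c(O[Si](C)(C)C)c1C(=C)O[Si](C)(C)C)C=C(C(C)(O)c1c(OC)cc(OCOC)cc1OC)C(C)(C)O2 | intermediate (not isolated)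
13 | 1-(3-{1-[2,6-dimethoxy-4-(methoxymethoxy)phenyl]ethenyl}-5-hydroxy-7-methoxy-2,2-dimethyl-2H-chromen-6-yl)ethanone | COc1cc2c(c(O)c1C(C)=O)C=C(C(=C)c1c(OC)cc(OCOC)cc1OC)C(C)(C)O2 | intermediate
14 | 1-(3-{(1S)-1-[2,6-dimethoxy-4-(methoxymethoxy)phenyl]ethyl}-5-hydroxy-7-methoxy-2,2-dimethyl-2H-chromen-6-yl)ethanone | COc1cc2c(c(O)c1C(C)=O)C=C([C@H](C)c1c(OC)cc(OCOC)cc1OC)C(C)(C)O2 | intermediate
15 | 1-{5-hydroxy-3-[(1S)-1-(4-hydroxy-2,6-dimethoxyphenyl)ethyl]-7-methoxy-2,2-dimethyl-2H-chromen-6-yl}ethanone | COc1cc2c(c(O)c1C(C)=O)C=C([C@H](C)c1c(OC)cc(O)cc1OC)C(C)(C)O2 | intermediate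
16 | 3-methylbut-2-enal | CC(C)=CC=O | starting material
17 | 1-{3-[(1S)-1-(5,7-dimethoxy-2,2-dimethyl-2H-chromen-6-yl)ethyl]-5-hydroxy-7-methoxy-2,2-dimethyl-2H-chromen-6-yl}ethanone (CNP0303487.1) | COc1cc2c(c(O)c1C(C)=O)C=C([C@H](C)c1c(OC)cc3c(c1OC)C=CC(C)(C)O3)C(C)(C)O2 | target

## Step count and least certain steps

Total: 9 steps. Longest linear sequence: 8 steps (3 to 17 through steps 2 to 9); step 1 is the one-step branch to 2.

**Step 5 (key step).** The most likely failure is that the conjugate addition is too slow: the phenoxide of 2 is stabilised by two carbonyl groups and the β-carbon of 7 is fully substituted, so the retro-oxa-Michael reaction and slow self-condensation of 2 through its acetyl methyl group could win. Fallback, from 2 and 16, returning at 10: ring B is closed with the more reactive β,β-dimethyl enal. 2 and 16 (K2CO3, 1,4-dioxane, 100 °C) should give 6-acetyl-5-hydroxy-7-methoxy-2,2-dimethyl-2H-chromene-3-carbaldehyde F1 by the best-precedented form of the same domino, and the aryl half is then added as a nucleophile. 3,5-Dimethoxyphenol is silylated (iPr3SiCl, imidazole) to (3,5-dimethoxyphenoxy)tri(propan-2-yl)silane F2. F2 is lithiated between its methoxy groups (n-BuLi, THF, 0 °C; the bulky silyloxy group does not direct) and added in excess to F1; the first equivalents are consumed by the phenol and by enolisation of the acetyl group, which shields that ketone. This gives the racemic secondary carbinol F3. MnO2 oxidises it to the silyl-protected aroylchromene F4, which is never exposed to hot carbonate. Bu4NF gives the phenol ketone F5, and MOMCl/iPr2NEt (1 equiv; the chelated ring A hydroxyl is left) returns 10.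

**Step 7.** The most likely failures are poor facial discrimination between two bulky substituents at C9, or competing reduction of the C3=C4 bond once the terminal alkene is consumed. Fallback, from 13, returning at 14: the terminal alkene is reduced without asymmetric induction but with high site selectivity by diimide (2-nitrobenzenesulfonylhydrazide, Et3N, CH2Cl2, rt) or with RhCl(PPh3)3/H2. This gives racemic 1-(3-{1-[2,6-dimethoxy-4-(methoxymethoxy)phenyl]ethyl}-5-hydroxy-7-methoxy-2,2-dimethyl-2H-chromen-6-yl)ethanone F6, which is resolved by preparative HPLC on a polysaccharide carbamate chiral stationary phase to give 14.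

**Step 6.** The most likely failures are incomplete addition to the C9 carbonyl, which is flanked by a di-ortho-substituted arene and by C3 with its quaternary neighbour, or early loss of the silyl masks followed by attack on the acetyl group. Fallback, from 10, returning at 13: methylenation replaces addition and dehydration. 10 is converted (KN(SiMe3)2, tBuMe2SiCl, THF, −78 → 0 °C) into the isolable, characterisable [2,6-dimethoxy-4-(methoxymethoxy)phenyl]{5-(tert-butyldimethylsilyloxy)-6-[1-(tert-butyldimethylsilyloxy)ethenyl]-7-methoxy-2,2-dimethyl-2H-chromen-3-yl}methanone F7. F7 is methylenated at C9 with Cp2Ti(μ-Cl)(μ-CH2)AlMe2 (toluene/THF, 0 °C → rt); the titanium methylidene reacts by [2+2] cycloaddition and cycloreversion, is little affected by hindrance and cannot enolise. This gives the bis-silylated diene F8, and Bu4NF/AcOH then returns 13.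

**Step 1.** The most likely failure is formylation at the wrong ring carbon (C5, between OH and OMe), since both free positions are activated by the same donors. Fallback, from 1, returning at 2: the non-chelated 4-hydroxyl is alkylated selectively (MOMCl, K2CO3, acetone) to 1-[2-hydroxy-6-methoxy-4-(methoxymethoxy)phenyl]ethanone F9. Magnesium-mediated ortho-formylation (MgCl2, Et3N, paraformaldehyde, MeCN, reflux) can only take place next to the one free phenol, that is at C3, and gives 3-acetyl-2-hydroxy-4-methoxy-6-(methoxymethoxy)benzaldehyde F10. HCl/MeOH then returns 2.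

**Step 9.** The most likely failures are condensation of the enal with the acetyl methyl group or oligomerisation of the enal before the ortho carbon of the phenol is alkylated. Fallback, from 15, returning at 17: the ring C phenol alone is O-alkylated with 3-chloro-3-methylbut-1-yne (CuCl2 cat., DBU, MeCN, 0 °C; the chelated ring A hydroxyl does not react) to the propargyl ether 1-{3-[(1S)-1-{2,6-dimethoxy-4-[(2-methylbut-3-yn-2-yl)oxy]phenyl}ethyl]-5-hydroxy-7-methoxy-2,2-dimethyl-2H-chromen-6-yl}ethanone F11. Heating F11 (xylene, 140 °C) should give 17 by aromatic Claisen rearrangement, 1,5-hydrogen shift and oxa-6π-electrocyclisation.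

## Further compounds

F1 | step 5 | 6-acetyl-5-hydroxy-7-methoxy-2,2-dimethyl-2H-chromene-3-carbaldehyde | COc1cc2c(c(O)c1C(C)=O)C=C(C=O)C(C)(C)O2
F2 | step 5 | (3,5-dimethoxyphenoxy)tri(propan-2-yl)silane | COc1cc(OC)cc(O[Si](C(C)C)(C(C)C)C(C)C)c1
F3 | step 5 | rac-1-[3-({2,6-dimethoxy-4-[tri(propan-2-yl)silyloxy]phenyl}(hydroxy)methyl)-5-hydroxy-7-methoxy-2,2-dimethyl-2H-chromen-6-yl]ethanone | COc1cc2c(c(O)c1C(C)=O)C=C(C(O)c1c(OC)cc(O[Si](C(C)C)(C(C)C)C(C)C)cc1OC)C(C)(C)O2
F4 | step 5 | (6-acetyl-5-hydroxy-7-methoxy-2,2-dimethyl-2H-chromen-3-yl){2,6-dimethoxy-4-[tri(propan-2-yl)silyloxy]phenyl}methanone | COc1cc2c(c(O)c1C(C)=O)C=C(C(=O)c1c(OC)cc(O[Si](C(C)C)(C(C)C)C(C)C)cc1OC)C(C)(C)O2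
F5 | step 5 | (6-acetyl-5-hydroxy-7-methoxy-2,2-dimethyl-2H-chromen-3-yl)(4-hydroxy-2,6-dimethoxyphenyl)methanone | COc1cc2c(c(O)c1C(C)=O)C=C(C(=O)c1c(OC)cc(O)cc1OC)C(C)(C)O2
F6 | step 7 | rac-1-(3-{1-[2,6-dimethoxy-4-(methoxymethoxy)phenyl]ethyl}-5-hydroxy-7-methoxy-2,2-dimethyl-2H-chromen-6-yl)ethanone (racemate) | COc1cc2c(c(O)c1C(C)=O)C=C(C(C)c1c(OC)cc(OCOC)cc1OC)C(C)(C)O2
F7 | step 6 | [2,6-dimethoxy-4-(methoxymethoxy)phenyl]{5-(tert-butyldimethylsilyloxy)-6-[1-(tert-butyldimethylsilyloxy)ethenyl]-7-methoxy-2,2-dimethyl-2H-chromen-3-yl}methanone | COc1cc2c(c(O[Si](C)(C)C(C)(C)C)c1C(=C)O[Si](C)(C)C(C)(C)C)C=C(C(=O)c1c(OC)cc(OCOC)cc1OC)C(C)(C)O2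
F8 | step 6 | tert-butyl{[1-(5-(tert-butyldimethylsilyloxy)-3-{1-[2,6-dimethoxy-4-(methoxymethoxy)phenyl]ethenyl}-7-methoxy-2,2-dimethyl-2H-chromen-6-yl)ethenyl]oxy}dimethylsilane | COc1cc2c(c(O[Si](C)(C)C(C)(C)C)c1C(=C)O[Si](C)(C)C(C)(C)C)C=C(C(=C)c1c(OC)cc(OCOC)cc1OC)C(C)(C)O2
F9 | step 1 | 1-[2-hydroxy-6-methoxy-4-(methoxymethoxy)phenyl]ethanone | CC(=O)c1c(O)cc(OCOC)cc1OC
F10 | step 1 | 3-acetyl-2-hydroxy-4-methoxy-6-(methoxymethoxy)benzaldehyde | CC(=O)c1c(O)c(C=O)c(OCOC)cc1OC
F11 | step 9 | 1-{3-[(1S)-1-{2,6-dimethoxy-4-[(2-methylbut-3-yn-2-yl)oxy]phenyl}ethyl]-5-hydroxy-7-methoxy-2,2-dimethyl-2H-chromen-6-yl}ethanone | COc1cc2c(c(O)c1C(C)=O)C=C([C@H](C)c1c(OC)cc(OC(C)(C)C#C)cc1OC)C(C)(C)O2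
A1 | alternative 1 | 6-bromo-3-[(1S)-1-(5,7-dimethoxy-2,2-dimethyl-2H-chromen-6-yl)ethyl]-7-methoxy-5-(methoxymethoxy)-2,2-dimethyl-2H-chromene | COc1cc2c(c(OCOC)c1Br)C=C([C@H](C)c1c(OC)cc3c(c1OC)C=CC(C)(C)O3)C(C)(C)O2
A2 | alternative 1 | 6-bromo-3-[(1R)-1-(5,7-dimethoxy-2,2-dimethyl-2H-chromen-6-yl)ethyl]-7-methoxy-5-(methoxymethoxy)-2H-chromen-2-one | COc1cc2c(c(OCOC)c1Br)C=C([C@H](C)c1c(OC)cc3c(c1OC)C=CC(C)(C)O3)C(=O)O2
A3 | alternative 2 | 6-{(1S)-1-[6-bromo-7-methoxy-5-(methoxymethoxy)-2,2-dimethyl-2H-chromen-3-yl]ethyl}-5-hydroxy-2,2-dimethyl-7-[tri(propan-2-yl)silyloxy]-2,3-dihydro-4H-chromen-4-one | COc1cc2c(c(OCOC)c1Br)C=C([C@H](C)c1c(O)c3c(cc1O[Si](C(C)C)(C(C)C)C(C)C)OC(C)(C)CC3=O)C(C)(C)O2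
A4 | alternative 2 | 6-(diazoacetyl)-2,2-dimethyl-2,3-dihydro-4H-pyran-4-one | CC1(C)CC(=O)C=C(C(=O)C=[N+]=[N-])O1
A5 | alternative 2 | ({(3R)-3-[6-bromo-7-methoxy-5-(methoxymethoxy)-2,2-dimethyl-2H-chromen-3-yl]but-1-yn-1-yl}oxy)tri(propan-2-yl)silane | COc1cc2c(c(OCOC)c1Br)C=C([C@H](C)C#CO[Si](C(C)C)(C(C)C)C(C)C)C(C)(C)O2
A6 | alternative 3 | 1-[3-(1-{2,6-dimethoxy-4-[tri(propan-2-yl)silyloxy]phenyl}ethenyl)-5-hydroxy-7-methoxy-2,2-dimethyl-2H-chromen-6-yl]ethanone | COc1cc2c(c(O)c1C(C)=O)C=C(C(=C)c1c(OC)cc(O[Si](C(C)C)(C(C)C)C(C)C)cc1OC)C(C)(C)O2
A7 | alternative 3 | 1-{4-[(4-{2,6-dimethoxy-4-[tri(propan-2-yl)silyloxy]phenyl}-2-methylbut-3-yn-2-yl)oxy]-3-ethenyl-2-hydroxy-6-methoxyphenyl}ethanone | COc1cc(OC(C)(C)C#Cc2c(OC)cc(O[Si](C(C)C)(C(C)C)C(C)C)cc2OC)c(C=C)c(O)c1C(C)=O
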